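The data were generated by integration for an exercise; the scatter is artificial.

In a one-step world one reagent takes one substrate, so a flask with equal charges ends holding neither.

| flask | left-handed substrate | right-handed substrate | reagent | free catalyst | remark | time |
|---|---|---|---|---|---|---|
| winter | 0.020 M | 0.020 M | 0.040 M | 2.8 mM | run made earlier |  |
| dusk | 0.040 M | 0.040 M | 0.040 M | 1.9 mM | run made earlier |  |
| ochre | 0.020 M | 0.020 M | 0.0400 M | 1.9 mM |  | 40 min |
| blue | 0.020 M | 0.020 M | 0.0800 M | 1.9 mM |  | 40 min |

- winter (time / min: right-handed substrate / %, left-handed substrate / %): 0.833: 29.8, 12.9; 2.00: 24.0, 5.9; 4.00: 21.5, 5.1; 6.00: 18.5, 3.5; 8.00: 19.0, 3.8; 12.0: 18.5, 2.6; 15.0: 19.8, 2.8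
- dusk (time / min: right-handed substrate / %, left-handed substrate / %): 2.00: 35.7, 20.1; 4.00: 35.3, 19.0; 6.00: 36.1, 20.1; 8.00: 35.3, 20.5; 10.0: 34.4, 18.6; 12.0: 35.1, 21.6; 15.0: 38.4, 21.3

(scatter of a reading: 1 percentage point)

- free catalyst is single-handed; left-handed substrate and right-handed substrate are mirror images of each other, charged as a racemate, each of them at the stated concentration
- an excess is the difference of the two amounts in percent of their sum
- an excess is below zero if the other one leads

- the winner by excess of right-handed substrate over left-handed substrate among what is left of the two; "neither" if no more than 2 percentage points parts them (ochre / blue / neither)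
- excess of right-handed substrate over left-handed substrate among what is left of the two at the end, ochre
- excess of right-handed substrate over left-handed substrate among what is left of the two at the end, blue

1. The puzzle: the winter run has 0.040 M of reagent against 0.0400 M of the two substrates together, yet at 15.0 min we still read 22.6% of that substrate.

2. Within their scatter the late readings of both runs stop moving, so we take it that reagent also went elsewhere, one reagent per substrate otherwise. The last winter reading puts that loss at 0.00904 M. The dusk run, with the catalyst charge of ochre and blue, averages 20.2% left-handed and 35.8% right-handed substrate, so we reckon its loss at 0.00474 M.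

3. Dusk reads 2.71 for s, the selectivity factor: the logarithm of the left-handed fraction of its own charge remaining over the same logarithm for the right-handed. Where s holds, the right-handed fraction left is the left-handed fraction to the power 1/s.

4. Let the depth be minus the logarithm of the left-handed fraction. The reckoned dusk loss comes to 0.00522 M of reagent per unit depth. We assume the same loss in ochre and blue, with reagent as limiting reagent: a flask stops where substrate taken plus loss equals the charge.

5. By our reckoning ochre at depth 2.3 keeps 10.0% left-handed and 42.8% right-handed of each charge. That needs 0.0415 M of reagent, close to 0.0400 M, and gives an excess of 62.0%. Blue at depth 8 needs 0.0807 M against 0.0800 M, with excess 98.7%.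

6. The forecast says 63% for ochre, below which our figure lies, and 99% for blue, so it names blue as the winner: “Waste therefore looks like catalyst-independent reagent decay competing with catalysed reaction.”

7. The flasks give 65.4% for ochre and 95.6% for blue, so blue leads.

    reagent + free catalyst + right-handed substrate → free catalyst + right-handed product (k = 10000 M⁻² min⁻¹)
    2 free catalyst → spent catalyst A (k = 15.0 M⁻¹ min⁻¹)
    reagent + free catalyst → spent catalyst B (k = 1.30 M⁻¹ min⁻¹)
    reagent + free catalyst + left-handed substrate → free catalyst + left-handed product (k = 29000 M⁻² min⁻¹)
    2 reagent → self-condensation product (k = 8.40 M⁻¹ min⁻¹)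

8. At 40.0 min ochre keeps 0.050% of its reagent, less than the 44% of right-handed substrate still there. Its 9.2% of the left-handed charge gives, through s, 41.5% of the right-handed charge against that 44%. A flask like blue with 0.020 M of reagent ends with 39.8% of the left-handed charge, so s gives 71.1% of the right-handed charge, and the flask holds 72.8%.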